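(All runs stem from a simulated flask on assumed constants; the scatter is artificial.)

| flask | G | L | X | temperature | remark | time |
|---|---|---|---|---|---|---|
| summer | 1.2 M | 1.56 M | 1.2 M | 80 °C | the very flask that is asked about, followed so far |  |
| spring | 1.2 M | 1.56 M | 1.2 M | 65 °C | run made earlier |  |
| flask | 1.2 M | 1.56 M | 1.20 M | 80 °C |  | 2.5 min |

summer run (percent of the G charged)

| time / s | Z / % |
|---|---|
| 10.0 | 32.5 |
| 20.0 | 28.7 |
| 30.0 | 29.4 |
| 50.0 | 29.8 |
| 80.0 | 29.5 |
| 90.0 | 29.3 |
| 120 | 29.1 |

spring run (percent of the G charged)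

| time / min | Z / % |
|---|---|
| 0.333 | 32.6 |
| 0.667 | 22.2 |
| 1.00 | 19.4 |
| 2.00 | 17.3 |
| 3.00 | 17.1 |
| 4.00 | 16.7 |

(scatter of a reading: 0.5 percentage points)

- birch: at 2.5 min take out 90% of the Z then present, then wait 5.0 min
- alder: at 2.5 min raise the temperature by 15 K, then wait 5.0 min
- ash: change nothing and wait 5.0 min more

- Z that was removed still counts
- the earlier runs were read with a standard deviation of 0.5 percentage points

- Z, in percent of the G first charged, at 2.5 min
- which option adds most Z ("none" when 2 percentage points or less is all one gets) (birch / alder / ash / none)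
- Z present, with what was taken out counted in, in percent of the G first charged, after birch
- Z present, with what was taken out counted in, in percent of the G first charged, after alder

Start from the leftover: once the summer readings go flat, at a mean of 29.3% of the G charged, the other 70.7% sits in forms you do not read. Their ratio is ω = 0.414, the Z odds, plateau Z over leftover G. The spring plateau reads 17.0%, so ω there is 0.205, and 15 K of heating lifts log10 ω by Φ = 0.305.

The summer readings are flat from 20.0 s and you wait 5.0 min, so I expect Z on its plateau (thermodynamic control), 29.3%, at 2.5 min and nothing from ash. I take birch to leave ω alone: what stays in the flask returns to the same share, for a total of 47.9%. Alder's rise equals the step between the two runs, so I let it raise log10 ω by Φ, which gives 45.6%. I commit to birch, by 2.3 points.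

Is one number enough? Not for the contents: the first summer reading, 32.5%, stands above the plateau, so the leftover may hold more than one form, and the return after birch is an assumption.

The forecast has 29.3% at the asked time, 44.5% after birch and 45% after alder, and picks alder where I pick birch: “Birch and alder nearly tie”. The flask gives 29.9%, 47.4% after birch and 39.2% after alder, so the best is birch, adding 17 points against 9.3 points, and ash adds 0 points.

    X + L ⇌ E (K = 1.10 M⁻¹, k = 5.50 M⁻¹ s⁻¹, Ea = 57.0 kJ mol⁻¹, ΔH = −8.00 kJ mol⁻¹)
    Z ⇌ Q (K = 0.960, k = 0.107 s⁻¹, Ea = 82.0 kJ mol⁻¹, ΔH = −63.0 kJ mol⁻¹)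
    G + L ⇌ Z (K = 2.53 M⁻¹, k = 0.893 M⁻¹ s⁻¹, Ea = 54.0 kJ mol⁻¹, ΔH = −16.0 kJ mol⁻¹)
    G ⇌ J (K = 0.600, k = 0.168 s⁻¹, Ea = 86.0 kJ mol⁻¹, ΔH = −90.0 kJ mol⁻¹)
    (constants at 80 °C)

In this flask, by each step alone and both ways together, G + L and Z relax with a half-life of 0.668 s, shorter than the 1.55 s of G and J, and both are short against 2.5 min. At 2.5 min ω in this flask is 0.427, and alder takes it to 0.645, a rise in log10 ω of 0.179 against Φ of 0.305. For the flask kept at 55 °C, the spring ω carried down at Φ per 15 K gives 0.128, and that flask holds Z at 13.8%, an ω of 0.160.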